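## Retrosynthetic overview

1. The hydroxyquinone comes last, by Teuber oxidation of a 2-alkyl-4-chloro-5-methylresorcinol (arene bought as orcinol).
2. The (E)-allylic carbinol comes from ligand-controlled addition of an aryl-bearing (E)-alkenylzinc (from a 2-butynyl arene) to a keto-aldehyde, selective for CHO over the ring C=O.
3. The keto-aldehyde comes from hydroboration–oxidation and double oxidation of a cyclohexenyl-acetaldehyde. That aldehyde comes from Claisen rearrangement of the vinyl ether of cis-(1R,4S)-2,3,4-trimethylcyclohex-2-en-1-ol, which makes the bond between the exocyclic CH2 and the quaternary ring carbon.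
4. Enabling feature: in the cyclohexanone ring the quaternary carbon is β to the carbonyl carbon, and its exocyclic CH2 leads to an oxygen-bearing carbon. With the C(=O)–CH(CH3) pair read as a hydroborated C=C, the unit O=C–CH2–C(quaternary)–C=C is a γ,δ-unsaturated aldehyde. The oxygen on the future ketone carbon can therefore deliver the two-carbon unit to its own ring face, cis to both flanking methyl-bearing carbons.
5. Ring order: cyclohexenone ring first (Michael/aldol annulation), aromatic ring carried intact, benzoquinone ring last.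

Key step: step 4

Assumption: the sense of induction of the prolinol catalyst (step 1) and of the amino alcohol ligand (step 10) is taken from the accepted models for these catalyst classes; if either proved opposite, the antipodal catalyst or ligand would be used.

## Route

Step 1
Reactants: 1 propanal; 2 pent-1-en-3-one
Product: 4 (S)-2,4-dimethylcyclohex-2-en-1-one, via (S)-2-methyl-5-oxoheptanal 3 (not isolated)
Conditions: (R)-2-[diphenyl(trimethylsilyloxy)methyl]pyrrolidine (5 mol %), ethyl 3,4-dihydroxybenzoate (20 mol %), neat, 4 °C; then pTsOH·H2O (10 mol %), PhMe, 60 °C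
Reagents that add atoms: none
Why: Enamine-mediated asymmetric Michael addition, in which the diarylsilyloxymethyl group shields one face of the E-enamine and so should fix the methyl-bearing centre as (S), is followed by acid-promoted intramolecular aldol condensation (Robinson-type annulation) of the ethyl ketone onto the aldehyde, the only enol/carbonyl pairing that closes a six-membered ring.

Step 2
Reactants: 4 (S)-2,4-dimethylcyclohex-2-en-1-one
Product: 6 (S)-2,3,4-trimethylcyclohex-2-en-1-one, via silyl enol ether 5 (not isolated)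
Conditions: Me2CuLi (1.3 equiv), TMSCl (2 equiv), THF, −78 → 0 °C; concentrate; Pd(OAc)2 (1.05 equiv), MeCN, 25 °C
Reagents that add atoms: lithium dimethylcuprate (Me2CuLi), [Li+].C[Cu-]C
Why: Cuprate conjugate addition with in situ silylation followed by Saegusa–Ito dehydrogenation amounts to β-methylation of the enone; the transient C3 centre is erased, the conjugated tetrasubstituted enone is the thermodynamic outcome of β-hydride elimination, and the C4 centre is not touched.

Step 3
Reactants: 6 (S)-2,3,4-trimethylcyclohex-2-en-1-one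
Product: 7 (1R,4S)-2,3,4-trimethylcyclohex-2-en-1-ol
Conditions: (S)-Me-CBS oxazaborolidine [(S)-1-methyl-3,3-diphenyltetrahydro-1H,3H-pyrrolo[1,2-c][1,3,2]oxazaborole] (10 mol %), BH3·SMe2 (0.6 equiv), THF, −20 °C; MeOH, then aq NH4Cl
Reagents that add atoms: none
Why: Corey–Bakshi–Shibata reduction, in which the tetrasubstituted alkenyl flank plays the large group (as aryl does in aryl alkyl ketones), so the (S)-catalyst should give the (1R) carbinol, cis to the C4 methyl, under reagent control that the remote C4 centre cannot override.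

Step 4
Reactants: 7 (1R,4S)-2,3,4-trimethylcyclohex-2-en-1-ol; 8 butyl vinyl ether
Product: 10 2-[(1S,6S)-1,2,6-trimethylcyclohex-2-en-1-yl]acetaldehyde, via allyl vinyl ether 9 (not isolated)
Conditions: Pd(OCOCF3)2 (2 mol %), 4,7-diphenyl-1,10-phenanthroline (2 mol %), Et3N (5 mol %), neat 8, 75 °C; evaporate, filter (basic Al2O3); PhMe, sealed tube, 180 °C
Reagents that add atoms: none
Why: Pd(OCOCF3)2-catalysed transfer vinylation turns the allylic alcohol into allyl vinyl ether 9, which on heating undergoes a concerted, suprafacial [3,3]-sigmatropic (Claisen) shift through a six-membered chair- or boat-like transition state: the pseudoaxial C–O bond breaks while the vinyl terminus bonds to the distal, methyl-bearing alkene carbon. The closest known reaction type is the thermal Claisen rearrangement of cyclohex-2-enyl vinyl ethers to cyclohexenylacetaldehydes with a new quaternary carbon. No ring is closed; the cyclohexene ring is kept and its double bond moves to the two carbons that later become the ketone carbon and its α-carbon. The one new stereocentre, the quaternary carbon, is set by 1,3-chirality transfer: the C–C bond must form on the ring face that carried the oxygen, so the (1R) carbinol of 7 dictates (S) at the quaternary carbon and puts the CH2 unit cis to the methyl on the neighbouring CH carbon, a relation that addition from outside, anti to that methyl, would not give. The step needs the [3,3] shift to outrun elimination or ionisation of the tetrasubstituted allylic ether and needs complete transfer of chirality; the neutral, base-buffered, acid-free medium and the intramolecular, stereospecific nature of the shift (the cis-1,4 isomer can place the oxygen pseudoaxial with the C4 methyl pseudoequatorial) should secure both.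

Step 5
Reactants: 10 2-[(1S,6S)-1,2,6-trimethylcyclohex-2-en-1-yl]acetaldehyde
Product: 12 (1S,2S,3S,4S)-3-(2-hydroxyethyl)-2,3,4-trimethylcyclohexan-1-ol, via organoborane 11 (not isolated)
Conditions: BH3·THF (4 equiv), THF, 0 → 25 °C; then NaOH (3 M aq), H2O2 (30 %), 0 → 25 °C
Reagents that add atoms: hydrogen peroxide, OO
Why: Brown hydroboration–oxidation with excess borane, which also reduces the aldehyde: boron adds to the CH end of the trisubstituted alkene and syn addition should occur on the face opposite the pseudoaxial CH2 chain of the neighbouring quaternary carbon, so the C2 hydrogen and C1 oxygen enter trans to that chain and the C2 methyl ends up cis to it, as the target requires.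

Step 6
Reactants: 12 (1S,2S,3S,4S)-3-(2-hydroxyethyl)-2,3,4-trimethylcyclohexan-1-ol
Product: 13 2-[(1S,2S,6S)-1,2,6-trimethyl-3-oxocyclohexyl]acetaldehyde
Conditions: Dess–Martin periodinane (2.6 equiv), CH2Cl2, 0 → 25 °C
Reagents that add atoms: none
Why: Dess–Martin oxidation converts both carbinols under non-enolising conditions that should leave the α-methyl stereocentre untouched; the trans relation of the ring hydroxyl and the side chain rules out lactol formation on the way.

Step 7
Reactants: 14 orcinol (5-methylbenzene-1,3-diol)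
Product: 15 4-chloro-5-methylbenzene-1,3-diol
Conditions: SO2Cl2 (1.0 equiv), Et2O, 0 °C
Reagents that add atoms: sulfuryl chloride, ClS(Cl)(=O)=O
Why: Electrophilic aromatic chlorination should go para to one hydroxyl and ortho to the other (the two such positions of orcinol are equivalent, the position between the hydroxyls is more hindered), and one equivalent of reagent stops it at the monochloride.

Step 8
Reactants: 15 4-chloro-5-methylbenzene-1,3-diol
Product: 16 2-chloro-1,5-bis(methoxymethoxy)-3-methylbenzene
Conditions: NaH (2.4 equiv), DMF, 0 °C; MOMCl (2.4 equiv), 0 → 25 °C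
Reagents that add atoms: chloromethyl methyl ether, COCCl
Why: Williamson-type O-alkylation of the bis-phenoxide; the MOM ethers withstand the organometallic steps and direct the metalation of step 9.

Step 9
Reactants: 16 2-chloro-1,5-bis(methoxymethoxy)-3-methylbenzene; 17 1-bromobut-2-yne
Product: 19 2-(but-2-yn-1-yl)-4-chloro-1,3-bis(methoxymethoxy)-5-methylbenzene, via aryllithium 18 (not isolated)
Conditions: n-BuLi (1.1 equiv), THF, 0 °C; CuI (10 mol %), 17 (1.3 equiv), −78 → 0 °C
Reagents that add atoms: none
Why: Directed ortho-metalation occurs at the ring carbon flanked by both MOM ethers (no hydrogen is ortho to chlorine, so no aryne can form), and copper-catalysed SN2 alkylation of the aryl anion with the primary propargylic bromide gives the 2-butynyl arene.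

Step 10
Reactants: 19 2-(but-2-yn-1-yl)-4-chloro-1,3-bis(methoxymethoxy)-5-methylbenzene; 13 2-[(1S,2S,6S)-1,2,6-trimethyl-3-oxocyclohexyl]acetaldehyde
Product: 22 (2S,3S,4S)-3-{(2S,3E)-5-[3-chloro-2,6-bis(methoxymethoxy)-4-methylphenyl]-2-hydroxy-3-methylpent-3-en-1-yl}-2,3,4-trimethylcyclohexan-1-one, via alkenylzirconocene chloride 20 (not isolated), via alkenyl(methyl)zinc 21 (not isolated)
Conditions: 19 (1.5 equiv), Cp2Zr(H)Cl (1.6 equiv), CH2Cl2, 25 °C; solvent change to PhMe; Me2Zn (1.5 equiv), −65 °C; (+)-MIB [(2R)-3-exo-morpholinoisoborneol] (10 mol %), 13, −30 → 0 °C; aq NH4Cl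
Reagents that add atoms: none
Why: Syn hydrozirconation should place zirconium on the less hindered, methyl-bearing alkyne carbon (excess hydride equilibrates the regioisomers), Zr-to-Zn transmetalation gives an (E)-alkenylzinc that keeps its geometry, and amino-alcohol-catalysed alkenylzinc addition should deliver it to the Re face of the aldehyde to set the (S) carbinol, while the ring ketone is inert to organozinc reagents.

Step 11
Reactants: 22 (2S,3S,4S)-3-{(2S,3E)-5-[3-chloro-2,6-bis(methoxymethoxy)-4-methylphenyl]-2-hydroxy-3-methylpent-3-en-1-yl}-2,3,4-trimethylcyclohexan-1-one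
Product: 23 (2S,3S,4S)-3-[(2S,3E)-5-(3-chloro-2,6-dihydroxy-4-methylphenyl)-2-hydroxy-3-methylpent-3-en-1-yl]-2,3,4-trimethylcyclohexan-1-one
Conditions: NaHSO4·SiO2, CH2Cl2, 25 °C
Reagents that add atoms: none
Why: Acid-catalysed acetal cleavage on a solid hydrogen sulfate, a mild method selective for phenolic MOM ethers, should free both phenols without ionising the allylic alcohol or epimerising the ketone α-centre.

Step 12
Reactants: 23 (2S,3S,4S)-3-[(2S,3E)-5-(3-chloro-2,6-dihydroxy-4-methylphenyl)-2-hydroxy-3-methylpent-3-en-1-yl]-2,3,4-trimethylcyclohexan-1-one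
Product: 24 2-chloro-5-hydroxy-6-{(2E,4S)-4-hydroxy-3-methyl-5-[(1S,2S,6S)-1,2,6-trimethyl-3-oxocyclohexyl]pent-2-en-1-yl}-3-methylcyclohexa-2,5-diene-1,4-dione
Conditions: (KSO3)2NO (Fremy's salt, 2.5 equiv), KH2PO4 buffer (pH 6), acetone/H2O, 0 → 25 °C
Reagents that add atoms: potassium nitrosodisulfonate (KSO3)2NO, [K+].[K+].[O-]S(=O)(=O)N([O])S(=O)(=O)[O-]
Why: Teuber oxidation: the phenoxyl radical couples with a second equivalent of the nitroxyl at the only unsubstituted ring carbon, para to one hydroxyl, and loss of the aminodisulfonate should give the 1,4-benzoquinone in which the other hydroxyl remains as the 2-hydroxy group; no stereocentre is affected.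

## Compound list

1 | propanal | CCC=O | starting material
2 | pent-1-en-3-one | CCC(=O)C=C | starting material
3 | (S)-2-methyl-5-oxoheptanal | CCC(=O)CC[C@H](C)C=O | intermediate
4 | (S)-2,4-dimethylcyclohex-2-en-1-one | O=C1CC[C@H](C)C=C1C | intermediate
5 | trimethyl{[(3R,4S)-2,3,4-trimethylcyclohex-1-en-1-yl]oxy}silane (silyl enol ether) | C[Si](C)(C)OC1=C(C)[C@H](C)[C@@H](C)CC1 | intermediate
6 | (S)-2,3,4-trimethylcyclohex-2-en-1-one | O=C1CC[C@H](C)C(C)=C1C | intermediate
7 | (1R,4S)-2,3,4-trimethylcyclohex-2-en-1-ol | O[C@@H]1CC[C@H](C)C(C)=C1C | intermediate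
8 | butyl vinyl ether | C=COCCCC | starting material
9 | (3R,6S)-3-(ethenyloxy)-1,2,6-trimethylcyclohex-1-ene (allyl vinyl ether) | C=CO[C@@H]1CC[C@H](C)C(C)=C1C | intermediate
10 | 2-[(1S,6S)-1,2,6-trimethylcyclohex-2-en-1-yl]acetaldehyde | O=CC[C@]1(C)C(C)=CCC[C@@H]1C | intermediate
11 | organoborane from 10 (drawn as the C-boryl, O-boryl bis-BH2 species) | BOCC[C@]1(C)[C@H](C)[C@@H](B)CC[C@@H]1C | intermediate
12 | (1S,2S,3S,4S)-3-(2-hydroxyethyl)-2,3,4-trimethylcyclohexan-1-ol | OCC[C@]1(C)[C@H](C)[C@@H](O)CC[C@@H]1C | intermediate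
13 | 2-[(1S,2S,6S)-1,2,6-trimethyl-3-oxocyclohexyl]acetaldehyde | O=CC[C@]1(C)[C@H](C)C(=O)CC[C@@H]1C | intermediate
14 | orcinol (5-methylbenzene-1,3-diol) | Cc1cc(O)cc(O)c1 | starting material
15 | 4-chloro-5-methylbenzene-1,3-diol | Cc1cc(O)cc(O)c1Cl | intermediate
16 | 2-chloro-1,5-bis(methoxymethoxy)-3-methylbenzene | COCOc1cc(C)c(Cl)c(OCOC)c1 | intermediate
17 | 1-bromobut-2-yne | CC#CCBr | starting material
18 | [3-chloro-2,6-bis(methoxymethoxy)-4-methylphenyl]lithium (aryllithium) | [Li]c1c(OCOC)cc(C)c(Cl)c1OCOC | intermediate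
19 | 2-(but-2-yn-1-yl)-4-chloro-1,3-bis(methoxymethoxy)-5-methylbenzene | CC#CCc1c(OCOC)cc(C)c(Cl)c1OCOC | intermediate
20 | (E)-alkenylzirconocene chloride, Cp2Zr(Cl)–C(CH3)=CH–CH2Ar, Ar = 3-chloro-2,6-bis(methoxymethoxy)-4-methylphenyl | C/C(=C\Cc1c(OCOC)cc(C)c(Cl)c1OCOC)[Zr](Cl)(C1C=CC=C1)C1C=CC=C1 | intermediate
21 | (E)-alkenyl(methyl)zinc, CH3Zn–C(CH3)=CH–CH2Ar, same Ar | C/C(=C\Cc1c(OCOC)cc(C)c(Cl)c1OCOC)[Zn]C | intermediate
22 | (2S,3S,4S)-3-{(2S,3E)-5-[3-chloro-2,6-bis(methoxymethoxy)-4-methylphenyl]-2-hydroxy-3-methylpent-3-en-1-yl}-2,3,4-trimethylcyclohexan-1-one | COCOc1cc(C)c(Cl)c(OCOC)c1C/C=C(\C)[C@@H](O)C[C@]1(C)[C@H](C)C(=O)CC[C@@H]1C | intermediate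
23 | (2S,3S,4S)-3-[(2S,3E)-5-(3-chloro-2,6-dihydroxy-4-methylphenyl)-2-hydroxy-3-methylpent-3-en-1-yl]-2,3,4-trimethylcyclohexan-1-one | Oc1cc(C)c(Cl)c(O)c1C/C=C(\C)[C@@H](O)C[C@]1(C)[C@H](C)C(=O)CC[C@@H]1C | intermediate
24 | 2-chloro-5-hydroxy-6-{(2E,4S)-4-hydroxy-3-methyl-5-[(1S,2S,6S)-1,2,6-trimethyl-3-oxocyclohexyl]pent-2-en-1-yl}-3-methylcyclohexa-2,5-diene-1,4-dione | CC1=C(Cl)C(=O)C(C/C=C(\C)[C@@H](O)C[C@]2(C)[C@H](C)C(=O)CC[C@@H]2C)=C(O)C1=O | target

## Step count and risks

Total step count: 12. Longest linear sequence: 9 (steps 1–6, then 10–12); the arene branch (steps 7–9) joins at step 10.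

Steps most likely to fail:

Step 4. The thermal shift may be outrun by elimination or ionisation of the hindered, tetrasubstituted allylic ether, or vinyl transfer to the hindered alcohol may stall. The fallback makes the same bond by an ester-enolate (Ireland–Claisen) rearrangement at much lower temperature. It sets out from 7: acetylation (Ac2O, DMAP, pyridine) should give (1R,4S)-2,3,4-trimethylcyclohex-2-en-1-yl acetate F1. LDA with TMSCl/Et3N in THF at −78 °C should give the silyl ketene acetal F2, which is expected to rearrange at 25–60 °C to the trimethylsilyl ester F3 and, on aqueous work-up, to 2-[(1S,6S)-1,2,6-trimethylcyclohex-2-en-1-yl]acetic acid F4. BH3·THF then reduces the acid and hydroborates the alkene (through 11), and NaOH/H2O2 brings the route back at diol 12.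

Step 10. Regiocontrol in the hydrozirconation of the unsymmetrical alkyne may be incomplete, or the ligand may control the face of this β-quaternary aldehyde only weakly. The fallback separates the two tasks. It sets out from 19: hydrozirconation (through 20) and iodinolysis with I2 should give 4-chloro-2-[(2E)-3-iodobut-2-en-1-yl]-1,3-bis(methoxymethoxy)-5-methylbenzene F5, which can be purified from its regioisomer. Nozaki–Hiyama–Kishi coupling with 13 (CrCl2, NiCl2 cat., DMSO), through the alkenylchromium dichloride F6, adds only to the aldehyde and should give 22 together with its carbinol epimer F7. These are diastereomers and are separated by chromatography. F7 is returned by Mitsunobu inversion (4-nitrobenzoic acid, PPh3, DIAD) to the inverted 4-nitrobenzoate F8 and methanolysis (K2CO3, MeOH), coming back to the route at 22.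

Step 11. Acid may ionise the secondary allylic alcohol, or a freed phenol may cyclise onto the trisubstituted alkene, before both MOM groups are gone. The fallback changes the phenol protecting group before the fragment union, so that the last deprotection is fluoride-mediated. It sets out from 19: HCl in MeOH should give 2-(but-2-yn-1-yl)-4-chloro-5-methylbenzene-1,3-diol F9, and TBSCl/imidazole in DMF its bis(tert-butyldimethylsilyl) ether F10. The step 10 protocol (alkenylzirconocene chloride F11, then alkenyl(methyl)zinc F12) with 13 should give the bis-silyl analogue of 22, F13. TBAF/AcOH in THF at 0 °C removes both aryl silyl ethers and comes back to the route at 23.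

## Further compounds

F1 | step 4 | (1R,4S)-2,3,4-trimethylcyclohex-2-en-1-yl acetate | CC(=O)O[C@@H]1CC[C@H](C)C(C)=C1C
F2 | step 4 | trimethyl[(1-{[(1R,4S)-2,3,4-trimethylcyclohex-2-en-1-yl]oxy}ethenyl)oxy]silane (silyl ketene acetal) | C=C(O[Si](C)(C)C)O[C@@H]1CC[C@H](C)C(C)=C1C
F3 | step 4 | trimethylsilyl 2-[(1S,6S)-1,2,6-trimethylcyclohex-2-en-1-yl]acetate | C[Si](C)(C)OC(=O)C[C@]1(C)C(C)=CCC[C@@H]1C
F4 | step 4 | 2-[(1S,6S)-1,2,6-trimethylcyclohex-2-en-1-yl]acetic acid | OC(=O)C[C@]1(C)C(C)=CCC[C@@H]1C
F5 | step 10 | 4-chloro-2-[(2E)-3-iodobut-2-en-1-yl]-1,3-bis(methoxymethoxy)-5-methylbenzene | C/C(I)=C\Cc1c(OCOC)cc(C)c(Cl)c1OCOC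
F6 | step 10 | (E)-alkenylchromium dichloride from F5 | C/C(=C\Cc1c(OCOC)cc(C)c(Cl)c1OCOC)[Cr](Cl)Cl
F7 | step 10 | (2S,3S,4S)-3-{(2R,3E)-5-[3-chloro-2,6-bis(methoxymethoxy)-4-methylphenyl]-2-hydroxy-3-methylpent-3-en-1-yl}-2,3,4-trimethylcyclohexan-1-one (carbinol epimer of 22) | COCOc1cc(C)c(Cl)c(OCOC)c1C/C=C(\C)[C@H](O)C[C@]1(C)[C@H](C)C(=O)CC[C@@H]1C
F8 | step 10 | 4-nitrobenzoate ester of 22 | COCOc1cc(C)c(Cl)c(OCOC)c1C/C=C(\C)[C@@H](OC(=O)c1ccc(cc1)[N+](=O)[O-])C[C@]1(C)[C@H](C)C(=O)CC[C@@H]1C
F9 | step 11 | 2-(but-2-yn-1-yl)-4-chloro-5-methylbenzene-1,3-diol | CC#CCc1c(O)cc(C)c(Cl)c1O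
F10 | step 11 | 2-(but-2-yn-1-yl)-1,3-bis(tert-butyldimethylsilyloxy)-4-chloro-5-methylbenzene | CC#CCc1c(O[Si](C)(C)C(C)(C)C)cc(C)c(Cl)c1O[Si](C)(C)C(C)(C)C
F11 | step 11 | (E)-alkenylzirconocene chloride from F10 | C/C(=C\Cc1c(O[Si](C)(C)C(C)(C)C)cc(C)c(Cl)c1O[Si](C)(C)C(C)(C)C)[Zr](Cl)(C1C=CC=C1)C1C=CC=C1
F12 | step 11 | (E)-alkenyl(methyl)zinc from F11 | C/C(=C\Cc1c(O[Si](C)(C)C(C)(C)C)cc(C)c(Cl)c1O[Si](C)(C)C(C)(C)C)[Zn]C
F13 | step 11 | (2S,3S,4S)-3-{(2S,3E)-5-[2,6-bis(tert-butyldimethylsilyloxy)-3-chloro-4-methylphenyl]-2-hydroxy-3-methylpent-3-en-1-yl}-2,3,4-trimethylcyclohexan-1-one | CC(C)(C)[Si](C)(C)Oc1cc(C)c(Cl)c(O[Si](C)(C)C(C)(C)C)c1C/C=C(\C)[C@@H](O)C[C@]1(C)[C@H](C)C(=O)CC[C@@H]1C
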